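**Retrosynthetic overview**
- Last bond: the C9–O ester, made by Mitsunobu inversion of the (9R)-alcohol with unprotected vanillic acid.
- The (9R)-alcohol comes from the achiral ring 9-ketone by enantioselective carbonyl reduction (the only stereocentre). The ketone is unmasked from an enol carbamate, and the 1,3(15)-diene comes from 1,4-dehydration of a C1 allylic alcohol.
- The only ring (eleven-membered) is closed at C1–C11. A Lewis-acid-bound (2E,6E)-enal (an oxy-farnesyl cation) is attacked by C11 of the terminal C10=C11 bond, as in farnesyl diphosphate → humulyl cation. The C10 cation is discharged by loss of a C9 stannyl group that sits next to a carbamate oxygen, so the C9 oxygen is installed in the ring-forming step.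
- Acyclic precursor: 8-bromogeranyl acetate (from geranyl acetate) plus lithiated prenyl carbamate (from prenol), then C9 stannylation and C1 oxidation.

Assumption: carbons keep farnesyl numbering C1–C15 throughout (ring = C1…C11, C11 = CMe2, C9 = carbinol carbon, C15 = exocyclic CH2), so the target is 9S (CIP order O > C10 > C8 > H); a species is numbered as a non-isolated intermediate when one stage of a one-pot operation hands it to the next stage or to the work-up.

**Step 1**
Reactants: 1 geranyl acetate
Product: 2 (2E,6E)-8-hydroxy-3,7-dimethylocta-2,6-dien-1-yl acetate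
Conditions: SeO2 (0.3 equiv), t-BuOOH (2 equiv), salicylic acid (cat.), CH2Cl2, 0 °C to rt
Reagents that add atoms: tert-butyl hydroperoxide CC(C)(C)OO
Why: Sharpless SeO2/t-BuOOH allylic oxidation (ene reaction, then [2,3]-sigmatropic shift) hydroxylates the (E)-methyl of the terminal trisubstituted alkene selectively and keeps the 6E geometry; no stereocentre is formed.

**Step 2**
Reactants: 2 (2E,6E)-8-hydroxy-3,7-dimethylocta-2,6-dien-1-yl acetate
Product: 3 (2E,6E)-8-bromo-3,7-dimethylocta-2,6-dien-1-yl acetate
Conditions: CBr4, PPh3, CH2Cl2, 0 °C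
Reagents that add atoms: carbon tetrabromide BrC(Br)(Br)Br
Why: Appel bromination turns the primary allylic alcohol into the bromide under neutral conditions without allylic transposition and leaves the acetate untouched.

**Step 3**
Reactants: 4 prenol
Product: 5 3-methylbut-2-en-1-yl N,N-diisopropylcarbamate
Conditions: i-Pr2NC(O)Cl (1.2 equiv), pyridine, 90 °C
Reagents that add atoms: N,N-diisopropylcarbamoyl chloride CC(C)N(C(C)C)C(Cl)=O
Why: O-carbamoylation (acyl substitution) installs the Hoppe carbamate, which directs α-lithiation and carries the future C9 oxygen.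

**Step 4**
Reactants: 5 3-methylbut-2-en-1-yl N,N-diisopropylcarbamate; 3 (2E,6E)-8-bromo-3,7-dimethylocta-2,6-dien-1-yl acetate
Product: 8 (2E,6E)-1-hydroxy-3,7,11-trimethyldodeca-2,6,10-trien-9-yl N,N-diisopropylcarbamate (racemic at C9), via lithio carbamate 6 (not isolated), via coupled acetate 7 (not isolated)
Conditions: 5 (1.2 equiv), n-BuLi, TMEDA, Et2O, −78 °C; then 3 added at −78 °C; then MeOH, K2CO3, rt
Reagents that add atoms: none
Why: Hoppe α-lithiation of the allyl carbamate followed by SN2 alkylation with the primary allylic bromide forms C8–C9 at the α-carbon because the γ,γ-dimethyl terminus blocks γ-attack; at −78 °C substitution of the allylic bromide outruns addition to the acetate, which is then removed by K2CO3/MeOH transesterification; C9 is racemic and is planarised in step 7.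

**Step 5**
Reactants: 8 (2E,6E)-1-hydroxy-3,7,11-trimethyldodeca-2,6,10-trien-9-yl N,N-diisopropylcarbamate
Product: 11 (2E,6E)-1-hydroxy-3,7,11-trimethyl-9-(trimethylstannyl)dodeca-2,6,10-trien-9-yl N,N-diisopropylcarbamate (racemic at C9), via dilithio species 9 (not isolated), via lithium alkoxide 10 (not isolated)
Conditions: s-BuLi (2.2 equiv), TMEDA, Et2O, −78 °C; Me3SnCl (1.1 equiv), −78 °C; then H2O
Reagents that add atoms: chlorotrimethylstannane C[Sn](C)(C)Cl
Why: After O-deprotonation, a second carbamate-directed Hoppe lithiation removes the allylic C9–H, and electrophilic stannylation goes to the α-carbon (γ-terminus blocked) to give a tertiary α-carbamoyloxy allylstannane, a homoenolate (d3) equivalent for C11; C9 stays racemic.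

**Step 6**
Reactants: 11 (2E,6E)-1-hydroxy-3,7,11-trimethyl-9-(trimethylstannyl)dodeca-2,6,10-trien-9-yl N,N-diisopropylcarbamate
Product: 12 (2E,6E)-3,7,11-trimethyl-1-oxo-9-(trimethylstannyl)dodeca-2,6,10-trien-9-yl N,N-diisopropylcarbamate (racemic at C9)
Conditions: MnO2 (excess), CH2Cl2, rt
Reagents that add atoms: none
Why: MnO2 allylic oxidation is selective for the primary allylic alcohol, keeps the 2E geometry, and is neutral enough for the allylstannane and the carbamate.

**Step 7**
Reactants: 12 (2E,6E)-3,7,11-trimethyl-1-oxo-9-(trimethylstannyl)dodeca-2,6,10-trien-9-yl N,N-diisopropylcarbamate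
Product: 14 (1Z,5E,9E)-4-hydroxy-3,3,6,10-tetramethylcycloundeca-1,5,9-trien-1-yl N,N-diisopropylcarbamate (racemic at the carbinol carbon C1), via difluoroboryl ether 13 (not isolated)
Conditions: BF3·OEt2 (2 equiv), CH2Cl2, 12 added over 10 h to 1 mM final, −78 °C; then H2O
Reagents that add atoms: none
Why: Lewis-acid-promoted intramolecular SE2′ addition of an α-oxygenated allylstannane to an aldehyde (Hoppe homoaldol in its stannane form, Marshall-type allylstannane macrocyclisation): the BF3-bound 2E-enal acts as an oxy-farnesyl cation and is attacked at C1 by C11 of the C10=C11 bond (the 1,11-closure of humulene biosynthesis), the 2E bond forbids six-ring closure onto C6=C7, and tin leaves from C9 to give the C9 enol carbamate (masked ketone, expected Z) and the gem-dimethyl quaternary C11; the C1 carbinol forms racemic and is removed in step 8.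

**Step 8**
Reactants: 14 (1Z,5E,9E)-4-hydroxy-3,3,6,10-tetramethylcycloundeca-1,5,9-trien-1-yl N,N-diisopropylcarbamate
Product: 17 (1Z,4E,9E)-3,3,10-trimethyl-6-methylidenecycloundeca-1,4,9-trien-1-yl N,N-diisopropylcarbamate (achiral), via sulfenate ester 15 (not isolated), via allylic sulfoxide 16 (not isolated)
Conditions: 2,4-(O2N)2C6H3SCl (1.2 equiv), Et3N, ClCH2CH2Cl, 0 °C to 80 °C
Reagents that add atoms: none
Why: Reich diene synthesis: O-sulfenylation, Mislow–Evans-type [2,3]-sigmatropic shift to the C3 sulfoxide (forming the 1E bond), then thermal syn-elimination, which prefers the methyl (C15) hydrogens over the non-activated C4 methylene and gives the exocyclic 1,3(15)-diene; the C1 stereocentre disappears and the enol carbamate is too electron-poor to be sulfenylated.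

**Step 9**
Reactants: 17 (1Z,4E,9E)-3,3,10-trimethyl-6-methylidenecycloundeca-1,4,9-trien-1-yl N,N-diisopropylcarbamate
Product: 19 (4E,9E)-3,3,10-trimethyl-6-methylidenecycloundeca-4,9-dien-1-one (achiral), via lithium enolate 18 (not isolated)
Conditions: MeLi (1.1 equiv), THF, −78 to 0 °C; then AcOH, −78 °C
Reagents that add atoms: none
Why: Nucleophilic acyl cleavage of the enol carbamate by MeLi releases the C9 lithium enolate, and kinetic C-protonation at −78 °C gives the ketone without moving the C6=C7 bond into conjugation.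

**Step 10**
Reactants: 19 (4E,9E)-3,3,10-trimethyl-6-methylidenecycloundeca-4,9-dien-1-one
Product: 20 (1R,4E,9E)-3,3,10-trimethyl-6-methylidenecycloundeca-4,9-dien-1-ol
Conditions: anti-Prelog ketoreductase (R-selective hit from a commercial panel), NADP+ (cat.), i-PrOH, KH2PO4/K2HPO4 buffer pH 7, DMSO (10%), 30 °C
Reagents that add atoms: none
Why: Enzymatic asymmetric carbonyl reduction: the ketoreductase delivers hydride from NADPH to one face of the C9 ketone, reading the bulky gem-dimethyl arm against the flat allylic arm, and sets 9R (anti-Prelog sense with the gem-dimethyl arm as the large group); i-PrOH recycles the cofactor.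

**Step 11**
Reactants: 20 (1R,4E,9E)-3,3,10-trimethyl-6-methylidenecycloundeca-4,9-dien-1-ol; 21 vanillic acid
Product: 22 (1S,4E,9E)-3,3,10-trimethyl-6-methylidenecycloundeca-4,9-dien-1-yl 4-hydroxy-3-methoxybenzoate
Conditions: PPh3, DIAD, THF, 0 °C to rt
Reagents that add atoms: none
Why: Mitsunobu esterification proceeds with clean SN2 inversion at C9 (9R → 9S), and the carboxylic acid (pKa about 4.5) is engaged in preference to the much less acidic phenol, so no phenol protection is needed.

**Compound list**
1 | geranyl acetate, (2E)-3,7-dimethylocta-2,6-dien-1-yl acetate | CC(C)=CCC/C(C)=C/COC(C)=O | starting material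
2 | (2E,6E)-8-hydroxy-3,7-dimethylocta-2,6-dien-1-yl acetate | OC/C(C)=C/CC/C(C)=C/COC(C)=O | intermediate
3 | (2E,6E)-8-bromo-3,7-dimethylocta-2,6-dien-1-yl acetate | BrC/C(C)=C/CC/C(C)=C/COC(C)=O | intermediate
4 | prenol, 3-methylbut-2-en-1-ol | CC(C)=CCO | starting material
5 | 3-methylbut-2-en-1-yl N,N-diisopropylcarbamate | CC(C)=CCOC(=O)N(C(C)C)C(C)C | intermediate
6 | 1-lithio-3-methylbut-2-en-1-yl N,N-diisopropylcarbamate (racemic; not isolated) | CC(C)=CC([Li])OC(=O)N(C(C)C)C(C)C | intermediate
7 | (2E,6E)-9-(N,N-diisopropylcarbamoyloxy)-3,7,11-trimethyldodeca-2,6,10-trien-1-yl acetate (racemic at C9; not isolated) | CC(C)=CC(OC(=O)N(C(C)C)C(C)C)C/C(C)=C/CC/C(C)=C/COC(C)=O | intermediate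
8 | (2E,6E)-1-hydroxy-3,7,11-trimethyldodeca-2,6,10-trien-9-yl N,N-diisopropylcarbamate (racemic at C9) | CC(C)=CC(OC(=O)N(C(C)C)C(C)C)C/C(C)=C/CC/C(C)=C/CO | intermediate
9 | O1,C9-dilithio derivative of 8 (lithium alkoxide at O1, lithium on C9; not isolated) | CC(C)=CC([Li])(OC(=O)N(C(C)C)C(C)C)C/C(C)=C/CC/C(C)=C/CO[Li] | intermediate
10 | lithium 1-alkoxide of 11 (not isolated) | CC(C)=CC([Sn](C)(C)C)(OC(=O)N(C(C)C)C(C)C)C/C(C)=C/CC/C(C)=C/CO[Li] | intermediate
11 | (2E,6E)-1-hydroxy-3,7,11-trimethyl-9-(trimethylstannyl)dodeca-2,6,10-trien-9-yl N,N-diisopropylcarbamate (racemic at C9) | CC(C)=CC([Sn](C)(C)C)(OC(=O)N(C(C)C)C(C)C)C/C(C)=C/CC/C(C)=C/CO | intermediate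
12 | (2E,6E)-3,7,11-trimethyl-1-oxo-9-(trimethylstannyl)dodeca-2,6,10-trien-9-yl N,N-diisopropylcarbamate (racemic at C9) | CC(C)=CC([Sn](C)(C)C)(OC(=O)N(C(C)C)C(C)C)C/C(C)=C/CC/C(C)=C/C=O | intermediate
13 | O-difluoroboryl ether of 14 (racemic; not isolated) | FB(F)OC1/C=C(\C)CC/C=C(\C)C/C(OC(=O)N(C(C)C)C(C)C)=C/C1(C)C | intermediate
14 | (1Z,5E,9E)-4-hydroxy-3,3,6,10-tetramethylcycloundeca-1,5,9-trien-1-yl N,N-diisopropylcarbamate (racemic at the carbinol carbon) | OC1/C=C(\C)CC/C=C(\C)C/C(OC(=O)N(C(C)C)C(C)C)=C/C1(C)C | intermediate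
15 | 2,4-dinitrobenzenesulfenate ester of 14 at the carbinol oxygen (racemic; not isolated) | [O-][N+](=O)c1ccc(SOC2/C=C(\C)CC/C=C(\C)C/C(OC(=O)N(C(C)C)C(C)C)=C/C2(C)C)c([N+](=O)[O-])c1 | intermediate
16 | (1Z,4E,9E)-6-(2,4-dinitrophenylsulfinyl)-3,3,6,10-tetramethylcycloundeca-1,4,9-trien-1-yl N,N-diisopropylcarbamate (stereoisomer mixture at C6 and S; not isolated) | CC1(S(=O)c2ccc(cc2[N+](=O)[O-])[N+](=O)[O-])/C=C/C(C)(C)/C=C(OC(=O)N(C(C)C)C(C)C)/C/C(C)=C/CC1 | intermediate
17 | (1Z,4E,9E)-3,3,10-trimethyl-6-methylidenecycloundeca-1,4,9-trien-1-yl N,N-diisopropylcarbamate (achiral) | C=C1/C=C/C(C)(C)/C=C(OC(=O)N(C(C)C)C(C)C)/C/C(C)=C/CC1 | intermediate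
18 | lithium (1Z,4E,9E)-3,3,10-trimethyl-6-methylidenecycloundeca-1,4,9-trien-1-olate (not isolated) | C=C1/C=C/C(C)(C)/C=C(O[Li])/C/C(C)=C/CC1 | intermediate
19 | (4E,9E)-3,3,10-trimethyl-6-methylidenecycloundeca-4,9-dien-1-one (achiral) | C=C1/C=C/C(C)(C)CC(=O)C/C(C)=C/CC1 | intermediate
20 | (1R,4E,9E)-3,3,10-trimethyl-6-methylidenecycloundeca-4,9-dien-1-ol | C=C1/C=C/C(C)(C)C[C@H](O)C/C(C)=C/CC1 | intermediate
21 | vanillic acid, 4-hydroxy-3-methoxybenzoic acid | COc1cc(C(=O)O)ccc1O | starting material
22 | (1S,4E,9E)-3,3,10-trimethyl-6-methylidenecycloundeca-4,9-dien-1-yl 4-hydroxy-3-methoxybenzoate | C=C1/C=C/C(C)(C)C[C@@H](OC(=O)c2ccc(O)c(OC)c2)C/C(C)=C/CC1 | target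

**Totals**
Total step count: 11. Longest linear sequence: 10 steps (1, 2, 4, 5, 6, 7, 8, 9, 10, 11, from geranyl acetate).

**Steps most likely to fail**

Step 7 (ring closure). An eleven-membered ring and a quaternary carbon are formed at once from a hindered tertiary stannane; oligomerisation, protodestannylation or a 1,3-stannyl shift may win. The fallback sets out from 8 and comes back at 14, replacing the open, Lewis-acid-driven closure by a Lewis-acid-free allylboration through a closed chair transition state. Compound 8 is lithiated as in step 5 and the dilithio species 9 is quenched with i-PrOBpin to give the lithium alkoxide boronate F1, and aqueous work-up gives the α-carbamoyloxy allylboronate alcohol F2. MnO2 oxidation gives the boronate enal F3. Heating F3 in toluene at 80 °C under high dilution gives the cyclised O-boryl ether F4 by γ-selective intramolecular allylboration, and hydrolysis of F4 returns 14.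

Step 8 (diene formation). The sulfoxide may eliminate toward C4 instead of C15, or the hindered C1 alcohol may not be sulfenylated. The fallback sets out from 14 and comes back at 17, using a π-allylpalladium elimination instead of a sigmatropic/syn-elimination sequence. ClCO2Me and pyridine convert 14 into the methyl carbonate F5. With Pd(PPh3)4 in dioxane at 100 °C, F5 ionises to the C1–C3 π-allyl complex, and β-hydride elimination from the C15 methyl gives 17 with loss of CO2 and methanol.

Step 10 (enantioselective reduction). Both ketone substituents begin with CH2, so a highly selective enzyme may not be found. The fallback sets out from 19 and comes back at 20, setting C9 by kinetic resolution instead of asymmetric reduction. NaBH4 in MeOH gives the racemic alcohol F6. Candida antarctica lipase B with vinyl acetate acylates the (R)-enantiomer (Kazlauskas rule with the gem-dimethyl arm as the large group) to the (R)-acetate F7, which is separated from the unreacted (S)-half of F6; that half is re-oxidised to 19 and recycled. K2CO3/MeOH on F7 returns 20.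

**Further compounds**
F1 | step 7 | lithium 1-alkoxide of F2 (racemic; not isolated) | CC(C)=CC(B1OC(C)(C)C(C)(C)O1)(OC(=O)N(C(C)C)C(C)C)C/C(C)=C/CC/C(C)=C/CO[Li]
F2 | step 7 | (2E,6E)-1-hydroxy-3,7,11-trimethyl-9-(4,4,5,5-tetramethyl-1,3,2-dioxaborolan-2-yl)dodeca-2,6,10-trien-9-yl N,N-diisopropylcarbamate (racemic) | CC(C)=CC(B1OC(C)(C)C(C)(C)O1)(OC(=O)N(C(C)C)C(C)C)C/C(C)=C/CC/C(C)=C/CO
F3 | step 7 | (2E,6E)-3,7,11-trimethyl-1-oxo-9-(4,4,5,5-tetramethyl-1,3,2-dioxaborolan-2-yl)dodeca-2,6,10-trien-9-yl N,N-diisopropylcarbamate (racemic) | CC(C)=CC(B1OC(C)(C)C(C)(C)O1)(OC(=O)N(C(C)C)C(C)C)C/C(C)=C/CC/C(C)=C/C=O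
F4 | step 7 | O-(4,4,5,5-tetramethyl-1,3,2-dioxaborolan-2-yl) ether of 14 (racemic; not isolated) | CC1(C)OB(OC2/C=C(\C)CC/C=C(\C)C/C(OC(=O)N(C(C)C)C(C)C)=C/C2(C)C)OC1(C)C
F5 | step 8 | methyl carbonate of 14 at the carbinol oxygen (racemic) | COC(=O)OC1/C=C(\C)CC/C=C(\C)C/C(OC(=O)N(C(C)C)C(C)C)=C/C1(C)C
F6 | step 10 | racemic (4E,9E)-3,3,10-trimethyl-6-methylidenecycloundeca-4,9-dien-1-ol | C=C1/C=C/C(C)(C)CC(O)C/C(C)=C/CC1
F7 | step 10 | (1R,4E,9E)-3,3,10-trimethyl-6-methylidenecycloundeca-4,9-dien-1-yl acetate | C=C1/C=C/C(C)(C)C[C@H](OC(C)=O)C/C(C)=C/CC1
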